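Which of north-east and west ends with the longer chains at 20 h, given the same charges of free monomer, initiator and impurity but different transfer agent?

the same everywhere: free monomer 2.2 M; initiator 130 mM; impurity 33 mM
- winter: transfer agent 0.43 M; run made earlier
- midnight: transfer agent 1.1 M; run made earlier
- north-east: transfer agent 0.660 M; time 20 h
- west: transfer agent 1.20 M; time 20 h

- winter (time / h: monomer in chains / %, free monomer / %): 0.833: 34.8, 63.9; 2.00: 61.8, 38.9; 4.00: 80.1, 20.1; 10.0: 94.0, 6.0
- midnight (time / h: monomer in chains / %, free monomer / %): 0.833: 33.3, 66.6; 2.00: 52.4, 46.6; 4.00: 67.1, 33.4; 10.0: 74.6, 25.5

(standard deviation of a reading: 0.5 percentage points)

- which of the two ends with the longer chains by the average number of monomer units in a chain (chains begun, living or dead) ("neither" if they lie within 10%) (north-east / west / neither)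
- average number of monomer units in a chain (chains begun, living or dead) at the end, north-east
- average number of monomer units in a chain (chains begun, living or dead) at the end, west

- the average divides the monomer in chains by the number of chains begun, living and dead together
- what was read earlier has a scatter of 0.5 percentage points, one standard deviation
- on the list of suspects stand: free monomer + initiator -> living end + monomer in chains; free monomer + living end -> monomer in chains + living end; living end + transfer agent -> dead chain; initiator + impurity -> spent initiator A; free monomer + initiator -> spent initiator B
- the earlier runs do not show the number of chains; that part of a forecast is a guess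

For whoever takes over the bench: let f be the fraction of charged free monomer left, T the transfer agent and L the living end. On the suspected steps, ln f falls at a rate proportional to L, and L dies pseudo-first-order in T, with T taken as constant. Integrating the rate in closed form, the stopped flask obeys −T·ln f = R, and this plateau reach, R, is the same for recipes differing in T alone. The last midnight reading, taken as that flask's stopping point, gives R = 1.50 M, a value that carries the scatter of the reading. The last winter reading gives a lower 1.21 M, so the winter flask is taken as unfinished at that reading.

When the next person comes, north-east should hold 10.3% of its free monomer and west 28.6%, the larger remainder. The earlier runs do not show chains, so this reckoning guesses that impurity spends its own charge of initiator, leaving 97.0 mM of chains. That gives 20.4 units in north-east against 16.2 in west. Leave the transfer agent as charged.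

The forecast says north-east, with 18 units in north-east and 14.2 in west, and of the chains it writes: “They lie between 97 mM (impurity kills initiator first) and 130 mM”. This reckoning takes the low end of that span, and its lengths are longer than the forecast's.

The simulation gives north-east, with 20.8 units in north-east and 16.6 in west.

    free monomer + initiator → living end + monomer in chains (k = 0.00264 M⁻¹ s⁻¹)
    free monomer + living end → monomer in chains + living end, rate k2*[living end]*[free monomer] (k = 0.00157 M⁻¹ s⁻¹)
    living end + transfer agent → dead chain (kL = 1.07 × 10⁻⁴ M⁻¹ s⁻¹)
    initiator + impurity → spent initiator A (k = 2.27 M⁻¹ s⁻¹)
    free monomer + initiator → spent initiator B (k = 6.06 × 10⁻⁵ M⁻¹ s⁻¹)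

In north-east the living end's half-life against transfer agent, 3.2 h at the end, is shorter than the run. Beside 0.0938 M of dead chain stands 0.00106 M of living end at that time, and at 200 h the north-east average reads 20.9. Chains begun in north-east come to 0.0949 M at 20.0 h, fewer than the 97.0 mM guessed here. For a neighbour, north-east with 1.7 M of transfer agent, R gives 41.4% of free monomer left and 13.3 units. The computed flask leaves 41% and reads 13.6.

The data stem from a simulated flask for an exercise; the scatter is artificial.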